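**Quick number.** If a quick number was what you wanted, I did not follow the flask minute by minute, though I kept your hunch that growth would carry the average past the mark.

free monomer 0.50 M; initiator 8.5 mM; time 1.5 min

- whether the average number of monomer units in a chain (chains begun, living or dead) reaches 30 by 1.5 min (yes / no)
- average number of monomer units in a chain (chains begun, living or dead) at 1.5 min

**The rule.** A free monomer and an initiator begin a chain of one unit, a living end adds free monomer, and a living end takes a free monomer and becomes a dead end. Adding and dying both run on [living end][free monomer], so I took the ratio of their constants, 100, as the run length, the units added per living end that dies (the kinetic chain length). Summed over time, the average in this flask is one plus the run length times the dead share of chains begun.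

**The clocks.** At the charge, an initiator waited 64.5 s and a living end lasted 31.2 s, against a run of 90 s. With [free monomer] held there, I reckoned 1.53 mM of living end at the end of the run and a dead share of 0.761. But that living end consumes free monomer with a time constant of 102 s, so I used the mean over an exponential fall, 0.332 M. My estimate of the dead share then came to 0.614, more than the 0.290 that 30 needs, so I said yes, with an average of 62.4.

**The result.** The forecast answered yes and 62, having “tracked the consumption against cumulative monomer exposure”. The flask gave yes and 62.4, reaching 30 at 0.378 min.

    free monomer + initiator → living end + monomer in chains (k1 = 0.031 L mol⁻¹ s⁻¹)
    free monomer + living end → monomer in chains + living end, rate k2*[living end]*[free monomer] (k2 = 6.4 L mol⁻¹ s⁻¹)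
    living end + free monomer → dead end (k3 = 0.064 L mol⁻¹ s⁻¹)

**Same ratio.** At 0.693 min, the half-life of free monomer was 0.88 min by growth and 88 min by the step making dead ends, a ratio of 100, the run length. At 15.0 min, the flask held 4.89 mM of dead end and 1.52 mM of living end, a dead share of 0.762, so the average there stood at 77.2.

(The constants used here come from no measurement, and the outcome is calculated.)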